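**Retrosynthetic overview**
1. Ring E (thiazine S,S-dioxide) is made last: hypotaurine adds S, then N, across the free C=C of quinone ring D, which is unmasked from a 5,8-dimethoxynaphthalene.
2. Ring B (seven-membered enol lactone) comes from acyl transfer of the ortho-carboxyl group to the dienol oxygen of a β-cyclocitral-type enal; the enal carbon comes from CO via the enol triflate of an α-aryl ketone.
3. Key disconnection: the aryl–C(quaternary) bond, from an arylzinc and a tertiary α-bromo ketone (enolonium equivalent) under nickel/chiral bis(oxazoline) catalysis; this sets the S centre.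
4. Ring order: A (2,6-dimethylcyclohexanone) and C (a 2-naphthoate) are bought and joined in the key step, then ring D is oxidised and masked, ring B is closed, ring D is unmasked, and ring E is added.

Assumption: the (S,S)-ligand of step 3 is taken to deliver the S quaternary centre; if the sense of induction is opposite, its (R,R)-enantiomer is used.

**Route**

Step 1
Reactants: 1 2,6-dimethylcyclohexanone
Product: 2 2-bromo-2,6-dimethylcyclohexanone (racemic, both diastereomers)
Conditions: Br2 (1.0 equiv), CH2Cl2, 0 °C to 20 °C
Reagents that add atoms: bromine (Br2), BrBr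
Why: Acid-catalysed α-bromination through the enol (both α-carbons are equivalent and tertiary) gives the tertiary α-bromo ketone that serves as the enolonium equivalent, and it is used as the racemic mixture so no stereocontrol is needed.

Step 2
Reactants: 3 methyl 3-aminonaphthalene-2-carboxylate
Product: 5 methyl 3-iodonaphthalene-2-carboxylate, via arenediazonium chloride 4 (not isolated)
Conditions: NaNO2, aq. HCl, 0 °C; then KI, 0 °C to 60 °C
Reagents that add atoms: potassium iodide (KI), [K+].[I-]; sodium nitrite (NaNO2), [Na+].[O-]N=O (one nitrogen of intermediate 4 only); hydrogen chloride, Cl (chloride of intermediate 4 only)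
Why: Diazotisation followed by iododediazoniation (Sandmeyer-type reaction) replaces NH2 by iodine ortho to the ester without touching the ester, and no stereocentre is involved.

Step 3
Reactants: 5 methyl 3-iodonaphthalene-2-carboxylate; 2 2-bromo-2,6-dimethylcyclohexanone
Product: 7 methyl 3-[(1S)-1,3-dimethyl-2-oxocyclohexyl]naphthalene-2-carboxylate (both C3 epimers), via arylzinc iodide 6 (not isolated)
Conditions: 5, Zn dust, LiCl, THF, 40 °C; then 2, NiCl2(MeOCH2CH2OMe) (10 mol %), (S,S)-2,2'-(propane-2,2-diyl)bis(4-phenyl-4,5-dihydro-1,3-oxazole) (13 mol %), MeOCH2CH2OMe/THF, −30 °C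
Reagents that add atoms: zinc (Zn), [Zn] (zinc of intermediate 6 only)
Why: Proposed new method: the tertiary α-bromo ketone acts as an enolonium (α-keto cation) equivalent, because monovalent nickel abstracts bromine to give a planar tertiary α-keto radical that is captured by the chiral bis(oxazoline)–arylnickel complex, and reductive elimination then joins two normally nucleophilic carbons (enolate α-carbon and aryl–metal carbon) and sets the S quaternary centre enantioconvergently from racemic 2; the closest known reaction type is the nickel/bis(oxazoline)-catalysed enantioconvergent Negishi arylation of racemic α-bromo ketones, including α-bromo-α-fluoro ketones that give fully substituted stereocentres, and the C3 epimers do not matter because C3 becomes sp2 in step 6.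

Step 4
Reactants: 7 methyl 3-[(1S)-1,3-dimethyl-2-oxocyclohexyl]naphthalene-2-carboxylate
Product: 8 methyl 3-[(1S)-1,3-dimethyl-2-oxocyclohexyl]-5,8-dioxo-5,8-dihydronaphthalene-2-carboxylate
Conditions: H5IO6 (4.2 equiv), CrO3 (10 mol %), MeCN, 5 °C to 20 °C
Reagents that add atoms: orthoperiodic acid (H5IO6), O=I(O)(O)(O)(O)O (the two quinone oxygens)
Why: CrO3-catalysed periodic acid oxidation of a naphthalene to the 1,4-naphthoquinone should occur on the unsubstituted ring, which is more electron-rich and less hindered than the ring carrying the ester and the tertiary alkyl group, and the quaternary centre is not touched.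

Step 5
Reactants: 8 methyl 3-[(1S)-1,3-dimethyl-2-oxocyclohexyl]-5,8-dioxo-5,8-dihydronaphthalene-2-carboxylate
Product: 10 methyl 3-[(1S)-1,3-dimethyl-2-oxocyclohexyl]-5,8-dimethoxynaphthalene-2-carboxylate, via hydroquinone 9 (not isolated)
Conditions: Na2S2O4, THF/H2O, 20 °C; then Me2SO4, K2CO3, acetone, 56 °C
Reagents that add atoms: dimethyl sulfate, COS(=O)(=O)OC
Why: Dithionite reduction and Williamson O-methylation mask ring D as a 1,4-dimethoxyarene that tolerates the base, palladium and tin hydride chemistry of steps 6 to 8, and the weak base cannot affect the quaternary centre.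

Step 6
Reactants: 10 methyl 3-[(1S)-1,3-dimethyl-2-oxocyclohexyl]-5,8-dimethoxynaphthalene-2-carboxylate
Product: 12 methyl 3-[(1S)-1,3-dimethyl-2-(trifluoromethanesulfonyloxy)cyclohex-2-en-1-yl]-5,8-dimethoxynaphthalene-2-carboxylate, via potassium enolate 11 (not isolated)
Conditions: KN(SiMe3)2, THF, −78 °C; then PhNTf2, −78 °C to 0 °C
Reagents that add atoms: N-phenylbis(trifluoromethanesulfonimide), O=S(=O)(N(c1ccccc1)S(=O)(=O)C(F)(F)F)C(F)(F)F; potassium bis(trimethylsilyl)amide (KN(SiMe3)2), C[Si](C)(C)[N-][Si](C)(C)C.[K+] (potassium of intermediate 11 only)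
Why: The ketone has a single α-hydrogen, so enol triflate formation is regiospecific, both C3 epimers converge to one alkene, trapping of the enolate outruns the thermodynamically unfavourable attack on the methyl ester, and the S centre has no α-hydrogen and cannot epimerise.

Step 7
Reactants: 12 methyl 3-[(1S)-1,3-dimethyl-2-(trifluoromethanesulfonyloxy)cyclohex-2-en-1-yl]-5,8-dimethoxynaphthalene-2-carboxylate
Product: 13 methyl 3-[(1S)-2-formyl-1,3-dimethylcyclohex-2-en-1-yl]-5,8-dimethoxynaphthalene-2-carboxylate
Conditions: CO (3 atm), Bu3SnH (slow addition), Pd(PPh3)4 (5 mol %), THF, 50 °C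
Reagents that add atoms: carbon monoxide, [C-]#[O+]
Why: Oxidative addition of the enol triflate to zerovalent palladium, CO insertion and tin hydride capture of the acylpalladium (Stille reductive carbonylation, formylation) give the β-cyclocitral-type enal, a reaction class that works on 2,6,6-trisubstituted cyclohexenyl triflates, and no stereocentre is formed.

Step 8
Reactants: 13 methyl 3-[(1S)-2-formyl-1,3-dimethylcyclohex-2-en-1-yl]-5,8-dimethoxynaphthalene-2-carboxylate
Product: 16 (S)-dimethoxy dienol lactone (seven-membered enol lactone ring B, ArC(=O)–O–CH=C, fused to the 5,8-dimethoxynaphthalene and to a 2-methylcyclohex-2-ene ring A; CH3-bearing ring-fusion carbon S), via potassium carboxylate 14 (not isolated), via mixed acetic anhydride 15 (not isolated)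
Conditions: KOSiMe3, THF, 50 °C; then Ac2O, toluene, 80 °C
Reagents that add atoms: potassium trimethylsilanolate (KOSiMe3), C[Si](C)(C)[O-].[K+] (potassium and one carboxylate oxygen of 14); acetic anhydride, CC(=O)OC(C)=O (acetyl group of intermediate 15 only)
Why: Anhydrous ester cleavage by silanolate, activation of the carboxylate as the mixed anhydride and O-acylation of the thermodynamic endocyclic dienol of the enal (enol lactonisation by the acetic anhydride/acetate method for oxo acids) close ring B and move the ring alkene to its final position, and the S centre is untouched.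

Step 9
Reactants: 16 (S)-dimethoxy dienol lactone
Product: 17 (S)-quinone dienol lactone (16 with the dimethoxyarene oxidised to the 1,4-naphthoquinone)
Conditions: (NH4)2Ce(NO3)6 (2.5 equiv), MeCN/H2O 2:1, 0 °C, 15 min
Reagents that add atoms: water, O (both quinone oxygens)
Why: Oxidative demethylation of the 1,4-dimethoxyarene by tetravalent cerium (two one-electron oxidations, with water supplying the quinone oxygens) is fast at 0 °C and should leave the acylated dienol and the stereocentre intact.

Step 10
Reactants: 17 (S)-quinone dienol lactone; 18 hypotaurine (2-aminoethanesulfinic acid)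
Product: 22 target CNP0348176.1, via sulfonyl hydroquinone 19 (not isolated), via sulfonyl quinone 20 (not isolated), via thiazine hydroquinone 21 (not isolated)
Conditions: MeCN/H2O 1:1, NaOAc/AcOH buffer (pH 5), O2 (1 atm), 20 °C to 40 °C
Reagents that add atoms: none
Why: At pH 5 the amine is protonated, so the sulfinate adds first (sulfa-Michael addition) to the quinone carbon β to the more electrophilic carbonyl (the one whose ring carbon is para to the lactone acyl group), autoxidation gives the sulfonyl quinone, and intramolecular aza-Michael addition at the neighbouring carbon followed by a second autoxidation closes ring E with the required regiochemistry (the thiazinoquinone annulation used for natural thiazinoquinones), leaving the stereocentre untouched.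

**Compound list**
1 | 2,6-dimethylcyclohexanone (cis/trans mixture) | CC1CCCC(C)C1=O | starting material
2 | 2-bromo-2,6-dimethylcyclohexanone (racemic, both diastereomers) | CC1CCCC(C)(Br)C1=O | intermediate
3 | methyl 3-aminonaphthalene-2-carboxylate | COC(=O)c1cc2ccccc2cc1N | starting material
4 | 3-(methoxycarbonyl)naphthalene-2-diazonium chloride | COC(=O)c1cc2ccccc2cc1[N+]#N.[Cl-] | intermediate
5 | methyl 3-iodonaphthalene-2-carboxylate | COC(=O)c1cc2ccccc2cc1I | intermediate
6 | [3-(methoxycarbonyl)naphthalen-2-yl]zinc iodide | COC(=O)c1cc2ccccc2cc1[Zn]I | intermediate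
7 | methyl 3-[(1S)-1,3-dimethyl-2-oxocyclohexyl]naphthalene-2-carboxylate (C3 epimers) | CC1CCC[C@](C)(C1=O)c1cc2ccccc2cc1C(=O)OC | intermediate
8 | methyl 3-[(1S)-1,3-dimethyl-2-oxocyclohexyl]-5,8-dioxo-5,8-dihydronaphthalene-2-carboxylate | CC1CCC[C@](C)(C1=O)c1cc2C(=O)C=CC(=O)c2cc1C(=O)OC | intermediate
9 | methyl 3-[(1S)-1,3-dimethyl-2-oxocyclohexyl]-5,8-dihydroxynaphthalene-2-carboxylate | CC1CCC[C@](C)(C1=O)c1cc2c(O)ccc(O)c2cc1C(=O)OC | intermediate
10 | methyl 3-[(1S)-1,3-dimethyl-2-oxocyclohexyl]-5,8-dimethoxynaphthalene-2-carboxylate | CC1CCC[C@](C)(C1=O)c1cc2c(OC)ccc(OC)c2cc1C(=O)OC | intermediate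
11 | potassium enolate of 10 (enolate C=C between the carbonyl carbon and the CH3-bearing C3; quaternary carbon S) | CC1=C([O-])[C@@](C)(CCC1)c1cc2c(OC)ccc(OC)c2cc1C(=O)OC.[K+] | intermediate
12 | methyl 3-[(1S)-1,3-dimethyl-2-(trifluoromethanesulfonyloxy)cyclohex-2-en-1-yl]-5,8-dimethoxynaphthalene-2-carboxylate | CC1=C(OS(=O)(=O)C(F)(F)F)[C@@](C)(CCC1)c1cc2c(OC)ccc(OC)c2cc1C(=O)OC | intermediate
13 | methyl 3-[(1S)-2-formyl-1,3-dimethylcyclohex-2-en-1-yl]-5,8-dimethoxynaphthalene-2-carboxylate | CC1=C(C=O)[C@@](C)(CCC1)c1cc2c(OC)ccc(OC)c2cc1C(=O)OC | intermediate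
14 | potassium 3-[(1S)-2-formyl-1,3-dimethylcyclohex-2-en-1-yl]-5,8-dimethoxynaphthalene-2-carboxylate | CC1=C(C=O)[C@@](C)(CCC1)c1cc2c(OC)ccc(OC)c2cc1C(=O)[O-].[K+] | intermediate
15 | acetic 3-[(1S)-2-formyl-1,3-dimethylcyclohex-2-en-1-yl]-5,8-dimethoxynaphthalene-2-carboxylic anhydride | CC1=C(C=O)[C@@](C)(CCC1)c1cc2c(OC)ccc(OC)c2cc1C(=O)OC(C)=O | intermediate
16 | (S)-dimethoxy dienol lactone: seven-membered enol lactone ring B fused to 5,8-dimethoxynaphthalene and to 2-methylcyclohex-2-ene ring A, CH3-bearing fusion carbon S | CC1=CCC[C@]2(C)C1=COC(=O)c1cc3c(OC)ccc(OC)c3cc12 | intermediate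
17 | (S)-quinone dienol lactone: 16 with the dimethoxyarene replaced by the 1,4-naphthoquinone | CC1=CCC[C@]2(C)C1=COC(=O)c1cc3C(=O)C=CC(=O)c3cc12 | intermediate
18 | hypotaurine (2-aminoethanesulfinic acid) | NCCS(=O)O | starting material
19 | sulfonyl hydroquinone: hydroquinone form of 20 | CC1=CCC[C@]2(C)C1=COC(=O)c1cc3c(O)c(S(=O)(=O)CCN)cc(O)c3cc12 | intermediate
20 | sulfonyl quinone: 17 carrying SO2CH2CH2NH2 on the quinone carbon next to the C=O whose ring carbon is para to the quaternary-carbon substituent | CC1=CCC[C@]2(C)C1=COC(=O)c1cc3C(=O)C(S(=O)(=O)CCN)=CC(=O)c3cc12 | intermediate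
21 | thiazine hydroquinone: hydroquinone form of 22 | CC1=CCC[C@]2(C)C1=COC(=O)c1cc3c(O)c4c(NCCS4(=O)=O)c(O)c3cc12 | intermediate
22 | CNP0348176.1: (S)-quinone dienol lactone with the fused 3,4-dihydro-2H-1,4-thiazine 1,1-dioxide ring E (N on the quinone carbon next to the C=O para-related to the lactone carbonyl, S on the other) | CC1=CCC[C@]2(C)C1=COC(=O)c1cc3c(cc12)C(=O)C1=C(C3=O)S(=O)(=O)CCN1 | target

**Step count and risks**
Total steps: 10. Longest linear sequence: 9 steps (3 to 22, steps 2 to 10); step 1 is a one-step side branch.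

Risk 1, step 3 (key coupling). A tertiary radical must combine with an ortho-substituted arylnickel; HBr elimination or zinc enolate formation from 2 may compete, and the enantioselectivity is unproven. Fallback, setting out from 1 and 5 and coming back at 7: reverse which partner is umpoled. Ketone 1 is converted to the trimethylsilyl enol ether F1 (Me3SiCl, NaI, Et3N, MeCN). Iodide 5 is oxidised in the presence of mesitylene (3-ClC6H4CO3H, CF3SO3H, CH2Cl2) to the aryl(mesityl)iodonium triflate F2, an aryl cation equivalent. F1 and F2 are then joined with Cu(OSO2CF3)2 and chiral 2,2'-(propane-2,2-diyl)bis(4-phenyl-4,5-dihydro-1,3-oxazole) (enantiomer giving the S quaternary centre in this reaction) in CH2Cl2, through an electrophilic aryl–trivalent-copper species, to give 7.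

Risk 2, step 7 (formylation). The tetrasubstituted triflate next to a quaternary carbon may add slowly to palladium and give hydrodetriflation instead of CO insertion. Fallback, setting out from 12 and coming back at 13: Stille coupling of 12 with tributyl(vinyl)stannane (Pd(PPh3)4, dioxane, 90 °C) gives the vinyl diene F3. Its unhindered terminal vinyl group is then cleaved selectively (OsO4 cat., NaIO4, 2,6-lutidine, dioxane/H2O) to enal 13.

Risk 3, step 10 (thiazine annulation). If the amine attacks first, the regioisomer forms, and a free amine can also open the enol lactone. Fallback, setting out from 17 and 18 and coming back at 20: hypotaurine 18 is protected (Boc2O, NaOH, dioxane/H2O) as N-Boc hypotaurine sodium salt F4, so that only sulfur can add. Addition to 17 (AcOH, MeCN/H2O) gives the Boc-protected sulfonyl hydroquinone F5, and Ag2O oxidises it to the Boc-protected sulfonyl quinone F6. CF3CO2H in CH2Cl2 followed by NaHCO3 releases the amine as 20, which cyclises to 21 and is oxidised by air to 22.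

**Further compounds**
F1 | step 3 | [(2,6-dimethylcyclohex-1-en-1-yl)oxy]trimethylsilane | CC1CCCC(C)=C1O[Si](C)(C)C
F2 | step 3 | [3-(methoxycarbonyl)naphthalen-2-yl](2,4,6-trimethylphenyl)iodonium trifluoromethanesulfonate | COC(=O)c1cc2ccccc2cc1[I+]c1c(C)cc(C)cc1C.[O-]S(=O)(=O)C(F)(F)F
F3 | step 7 | methyl 3-[(1R)-2-ethenyl-1,3-dimethylcyclohex-2-en-1-yl]-5,8-dimethoxynaphthalene-2-carboxylate | CC1=C(C=C)[C@@](C)(CCC1)c1cc2c(OC)ccc(OC)c2cc1C(=O)OC
F4 | step 10 | sodium 2-[(tert-butoxycarbonyl)amino]ethanesulfinate | CC(C)(C)OC(=O)NCCS(=O)[O-].[Na+]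
F5 | step 10 | Boc-protected sulfonyl hydroquinone (19 with NH-Boc) | CC1=CCC[C@]2(C)C1=COC(=O)c1cc3c(O)c(S(=O)(=O)CCNC(=O)OC(C)(C)C)cc(O)c3cc12
F6 | step 10 | Boc-protected sulfonyl quinone (20 with NH-Boc) | CC1=CCC[C@]2(C)C1=COC(=O)c1cc3C(=O)C(S(=O)(=O)CCNC(=O)OC(C)(C)C)=CC(=O)c3cc12
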